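**Strategy.** Everything rests on disconnecting ring B across C1'–C6' and C2'–C3': a phenol whose C1' (bonded to C3) is para to the C4' hydroxyl is the aromatised form of a 4-substituted cyclohex-2-enone. A Robinson-type annulation of methyl vinyl ketone onto the acetaldehyde arm at C3 therefore makes both bonds and all of ring B in one operation, with the C4' oxygen already in place; the C3' prenyl group follows from that oxygen by a Claisen shift. The annulation substrate is (3S)-2-(chroman-3-yl)acetaldehyde carrying the 6-prenyl group, a 7-silyl ether and a C4 dioxolane that shields the C3 stereocentre, itself set by an asymmetric intramolecular Stetter reaction.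

Key step: step 7

Assumption: atom labels follow isoflavanone numbering (ring C: O1, C2, C3, C4; ring A: C4a–C8a; ring B: C1'–C6'), and the target SMILES corresponds to 3S; prenyl = 3-methylbut-2-en-1-yl, TIPS = triisopropylsilyl.

Assumption: the aminoindanol-derived triazolium catalyst of step 4 is used as the enantiomer that delivers 3S; its antipode is equally available should the sense of induction be the opposite.

Design remarks:
- O7 is carried as a TIPS ether, not as an acetal. An acetal is at risk under the silyl triflate of step 5, and its removal needs acid strong enough to enolise the unveiled, benzylic C3–H.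
- Ring B is aromatised before its prenyl group is introduced. A selenoxide on a carbon that also carries a prenyl group could eliminate into the side chain, whereas the ether/Claisen sequence has a single outcome.

**Step 1**
Reactants: 1 5-bromo-2,4-dihydroxybenzaldehyde
Product: 2 5-bromo-2-hydroxy-4-(TIPS-oxy)benzaldehyde
Conditions: i-Pr3SiCl (1.05 equiv), imidazole, CH2Cl2, 0 °C → rt
Reagents that add atoms: chlorotriisopropylsilane, CC(C)[Si](Cl)(C(C)C)C(C)C
Why: O-silylation, selective because the 2-hydroxyl is held in a hydrogen bond to the formyl oxygen while the more acidic 4-hydroxyl is free; the TIPS ether is chosen because it should survive the ketalisation and the basic steps and leaves with fluoride while C3 is still protected.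

**Step 2**
Reactants: 2 5-bromo-2-hydroxy-4-(TIPS-oxy)benzaldehyde; 3 tributyl(3-methylbut-2-en-1-yl)stannane
Product: 4 2-hydroxy-5-prenyl-4-(TIPS-oxy)benzaldehyde
Conditions: Pd(PPh3)4 (5 mol%), DMF, 95 °C, degassed
Reagents that add atoms: none
Why: Stille coupling of an aryl bromide with an allylic stannane, in which reductive elimination at the unsubstituted CH2 end of the allyl ligand should give the linear prenyl arene, and which tolerates the aldehyde, the chelated phenol and the silyl ether.

**Step 3**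
Reactants: 4 2-hydroxy-5-prenyl-4-(TIPS-oxy)benzaldehyde; 5 methyl (E)-4-bromobut-2-enoate
Product: 6 methyl (E)-4-[2-formyl-4-prenyl-5-(TIPS-oxy)phenoxy]but-2-enoate
Conditions: K2CO3 (1.5 equiv), dry acetone, rt
Reagents that add atoms: none
Why: Williamson ether synthesis, the salicylaldehyde phenoxide displacing the primary allylic bromide by direct SN2 substitution so that the E-enoate remains as the acceptor for ring closure.

**Step 4**
Reactants: 6 methyl (E)-4-[2-formyl-4-prenyl-5-(TIPS-oxy)phenoxy]but-2-enoate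
Product: 7 methyl 2-[(3S)-4-oxo-6-prenyl-7-(TIPS-oxy)chroman-3-yl]acetate
Conditions: aminoindanol-derived N-pentafluorophenyl triazolium tetrafluoroborate (20 mol%), KN(SiMe3)2 (18 mol%), toluene, rt
Reagents that add atoms: none
Why: Asymmetric intramolecular Stetter reaction, in which the carbene turns the formyl group into an acyl-anion equivalent that adds 6-exo-trig to the enoate and closes ring C, the rigid chiral backbone of the catalyst selecting the enoate face so that C3 is formed as S.

**Step 5**
Reactants: 7 methyl 2-[(3S)-4-oxo-6-prenyl-7-(TIPS-oxy)chroman-3-yl]acetate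
Product: 8 methyl 2-[(3S)-6-prenyl-7-(TIPS-oxy)spiro[chromane-4,2'-[1,3]dioxolan]-3-yl]acetate
Conditions: (Me3SiOCH2)2 (3 equiv), Me3SiOTf (10 mol%), CH2Cl2, −78 → −20 °C; pyridine quench
Reagents that add atoms: 1,2-bis(trimethylsilyloxy)ethane, C[Si](C)(C)OCCO[Si](C)(C)C
Why: Silyl-triflate-catalysed dioxolane formation driven by loss of hexamethyldisiloxane, run cold and aprotic so that C3 next to the carbonyl should not enolise and the alkene and aryl silyl ether are left alone; the ketal then removes all acidity from the C3–H for the basic steps that follow.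

**Step 6**
Reactants: 8 methyl 2-[(3S)-6-prenyl-7-(TIPS-oxy)spiro[chromane-4,2'-[1,3]dioxolan]-3-yl]acetate
Product: 9 2-[(3S)-6-prenyl-7-(TIPS-oxy)spiro[chromane-4,2'-[1,3]dioxolan]-3-yl]acetaldehyde
Conditions: i-Bu2AlH (1.1 equiv), CH2Cl2, −78 °C; MeOH, then aq potassium sodium tartrate
Reagents that add atoms: none
Why: Partial ester reduction, the tetrahedral aluminium hemiacetal (helped by chelation to a ketal oxygen) persisting at low temperature and releasing the aldehyde only on quench.

**Step 7**
Reactants: 9 2-[(3S)-6-prenyl-7-(TIPS-oxy)spiro[chromane-4,2'-[1,3]dioxolan]-3-yl]acetaldehyde; 10 methyl vinyl ketone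
Product: 13 4-[(3S)-6-prenyl-7-(TIPS-oxy)spiro[chromane-4,2'-[1,3]dioxolan]-3-yl]cyclohex-2-en-1-one (epimer mixture at the ring B methine), via keto-aldehyde Michael adduct 11 (not isolated), via ketol 12 (not isolated)
Conditions: 10 (1.5 equiv), 2-[diphenyl(trimethylsilyloxy)methyl]pyrrolidine (10 mol%, either enantiomer), ethyl 3,4-dihydroxybenzoate (20 mol%), toluene, 4 °C; then LiOH (0.2 equiv), i-PrOH, rt
Reagents that add atoms: none
Why: The secondary amine condenses with 9 to an enamine whose nucleophilic carbon (the future C1') adds to methyl vinyl ketone, forming C1'–C6' and giving keto-aldehyde 11 after hydrolysis; hydroxide then enolises the methyl ketone, which attacks the aldehyde carbon to form C2'–C3' (ketol 12), and loss of water gives enone 13. The closest known reaction type is the amine-catalysed Michael addition of alpha-unbranched aldehydes to enones followed by base-mediated aldol condensation, an enamine Robinson annulation to 4-substituted cyclohex-2-enones. Ring B closes in a 6-(enolendo)-exo-trig aldol step, the only six-membered closure open to 11. No stereocentre of the target is created: the ring B methine forms as a mixture and is erased on aromatisation, while C3 keeps its configuration because, flanked by the ketal, it has no acidic hydrogen. The step needs a single Michael addition at the aldehyde alpha carbon ahead of self-aldol and enone polymerisation, which the bulky diarylprolinol ether and the beta-branching of 9 should secure, and it needs the ketal and silyl ether to survive, which the weakly acidic co-catalyst and substoichiometric LiOH allow.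

**Step 8**
Reactants: 13 4-[(3S)-6-prenyl-7-(TIPS-oxy)spiro[chromane-4,2'-[1,3]dioxolan]-3-yl]cyclohex-2-en-1-one
Product: 17 4-[(3S)-6-prenyl-7-(TIPS-oxy)spiro[chromane-4,2'-[1,3]dioxolan]-3-yl]phenol, via alpha-prime phenylselenide 14 (not isolated), via selenoxide 15 (not isolated), via cyclohexa-2,5-dienone 16 (not isolated)
Conditions: LiN(i-Pr)2 (1.1 equiv), THF, −78 °C; PhSeBr (1.1 equiv); crude selenide: mCPBA (1.05 equiv), NaHCO3, CH2Cl2, −78 °C; i-Pr2NH (3 equiv), −78 °C → rt
Reagents that add atoms: none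
Why: Kinetic alpha-prime enolate selenenylation and selenoxide syn-elimination, where the only beta hydrogens sit on C6' so a single cross-conjugated dienone can form, and this tautomerises at once to the phenol, turning the C4' carbonyl into the ring B hydroxyl.

**Step 9**
Reactants: 18 2-methylbut-3-en-2-ol
Product: 19 tert-butyl 2-methylbut-3-en-2-yl carbonate
Conditions: n-BuLi (1.0 equiv), THF, 0 °C; Boc2O, 0 °C → rt
Reagents that add atoms: di-tert-butyl dicarbonate, CC(C)(C)OC(=O)OC(=O)OC(C)(C)C
Why: Acylation of the lithium alkoxide with the dicarbonate gives the mixed tertiary allylic carbonate, a standard precursor of a 1,1-dimethylallyl palladium cation.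

**Step 10**
Reactants: 17 4-[(3S)-6-prenyl-7-(TIPS-oxy)spiro[chromane-4,2'-[1,3]dioxolan]-3-yl]phenol; 19 tert-butyl 2-methylbut-3-en-2-yl carbonate
Product: 20 (3S)-3-{4-[(2-methylbut-3-en-2-yl)oxy]phenyl}-6-prenyl-7-(TIPS-oxy)spiro[chromane-4,2'-[1,3]dioxolane]
Conditions: 19 (1.5 equiv), Pd(PPh3)4 (2 mol%), THF, 0 °C
Reagents that add atoms: none
Why: Decarboxylative Tsuji–Trost etherification with zerovalent palladium, the phenoxide attacking the more substituted end of the allyl palladium cation at low temperature to give the tertiary aryl ether, the ring B hydroxyl being the only free hydroxyl in 17.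

**Step 11**
Reactants: 20 (3S)-3-{4-[(2-methylbut-3-en-2-yl)oxy]phenyl}-6-prenyl-7-(TIPS-oxy)spiro[chromane-4,2'-[1,3]dioxolane]
Product: 22 2-prenyl-4-[(3S)-6-prenyl-7-(TIPS-oxy)spiro[chromane-4,2'-[1,3]dioxolan]-3-yl]phenol, via ortho-dienone 21 (not isolated)
Conditions: PhNEt2, 130 °C
Reagents that add atoms: none
Why: Aromatic Claisen rearrangement, the [3,3] shift delivering the CH2 terminus of the tertiary allyl ether to an ortho carbon (C3' and C5' are equivalent and the para position is blocked by C3), followed by tautomerisation to the prenyl phenol without any acid.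

**Step 12**
Reactants: 22 2-prenyl-4-[(3S)-6-prenyl-7-(TIPS-oxy)spiro[chromane-4,2'-[1,3]dioxolan]-3-yl]phenol
Product: 24 (3S)-7-hydroxy-3-(4-hydroxy-3-prenylphenyl)-6-prenylchroman-4-one, via desilylated ketal 23 (not isolated)
Conditions: Bu4NF (1.2 equiv), THF, 0 °C; then 1 M aq HCl to pH 1–2, 0 °C → rt; NaHCO3 quench on completion
Reagents that add atoms: water, O
Why: Fluoride desilylation while the ketal still blocks enolisation at C3, then acid-catalysed hydrolysis of the dioxolane of a strongly donor-substituted aryl ketone, which should be fast in dilute acid at room temperature and too mild to enolise the isoflavanone or cyclise the ortho-prenyl phenols, so C3 stays S.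

**Compound list**
1 | 5-bromo-2,4-dihydroxybenzaldehyde | O=Cc1cc(Br)c(O)cc1O | starting material
2 | 5-bromo-2-hydroxy-4-[(triisopropylsilyl)oxy]benzaldehyde | O=Cc1cc(Br)c(O[Si](C(C)C)(C(C)C)C(C)C)cc1O | intermediate
3 | tributyl(3-methylbut-2-en-1-yl)stannane | CCCC[Sn](CCCC)(CCCC)CC=C(C)C | starting material
4 | 2-hydroxy-5-(3-methylbut-2-en-1-yl)-4-[(triisopropylsilyl)oxy]benzaldehyde | O=Cc1cc(CC=C(C)C)c(O[Si](C(C)C)(C(C)C)C(C)C)cc1O | intermediate
5 | methyl (E)-4-bromobut-2-enoate | COC(=O)/C=C/CBr | starting material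
6 | methyl (E)-4-{2-formyl-4-(3-methylbut-2-en-1-yl)-5-[(triisopropylsilyl)oxy]phenoxy}but-2-enoate | COC(=O)/C=C/COc1cc(O[Si](C(C)C)(C(C)C)C(C)C)c(CC=C(C)C)cc1C=O | intermediate
7 | methyl 2-[(3S)-6-(3-methylbut-2-en-1-yl)-4-oxo-7-[(triisopropylsilyl)oxy]chroman-3-yl]acetate | COC(=O)C[C@H]1COc2cc(O[Si](C(C)C)(C(C)C)C(C)C)c(CC=C(C)C)cc2C1=O | intermediate
8 | methyl 2-[(3S)-6-(3-methylbut-2-en-1-yl)-7-[(triisopropylsilyl)oxy]spiro[chromane-4,2'-[1,3]dioxolan]-3-yl]acetate | COC(=O)C[C@H]1COc2cc(O[Si](C(C)C)(C(C)C)C(C)C)c(CC=C(C)C)cc2C13OCCO3 | intermediate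
9 | 2-[(3S)-6-(3-methylbut-2-en-1-yl)-7-[(triisopropylsilyl)oxy]spiro[chromane-4,2'-[1,3]dioxolan]-3-yl]acetaldehyde | O=CC[C@H]1COc2cc(O[Si](C(C)C)(C(C)C)C(C)C)c(CC=C(C)C)cc2C13OCCO3 | intermediate
10 | methyl vinyl ketone (but-3-en-2-one) | CC(=O)C=C | starting material
11 | 5-oxo-2-[(3S)-6-(3-methylbut-2-en-1-yl)-7-[(triisopropylsilyl)oxy]spiro[chromane-4,2'-[1,3]dioxolan]-3-yl]hexanal, epimer mixture at C2 of the hexanal | O=CC(CCC(C)=O)[C@H]1COc2cc(O[Si](C(C)C)(C(C)C)C(C)C)c(CC=C(C)C)cc2C13OCCO3 | intermediate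
12 | 3-hydroxy-4-[(3S)-6-(3-methylbut-2-en-1-yl)-7-[(triisopropylsilyl)oxy]spiro[chromane-4,2'-[1,3]dioxolan]-3-yl]cyclohexan-1-one, diastereomer mixture | O=C1CC(O)C(CC1)[C@H]2COc3cc(O[Si](C(C)C)(C(C)C)C(C)C)c(CC=C(C)C)cc3C24OCCO4 | intermediate
13 | 4-[(3S)-6-(3-methylbut-2-en-1-yl)-7-[(triisopropylsilyl)oxy]spiro[chromane-4,2'-[1,3]dioxolan]-3-yl]cyclohex-2-en-1-one, epimer mixture at cyclohexenone C4 | O=C1C=CC(CC1)[C@H]2COc3cc(O[Si](C(C)C)(C(C)C)C(C)C)c(CC=C(C)C)cc3C24OCCO4 | intermediate
14 | 6-(phenylselanyl)-4-[(3S)-6-(3-methylbut-2-en-1-yl)-7-[(triisopropylsilyl)oxy]spiro[chromane-4,2'-[1,3]dioxolan]-3-yl]cyclohex-2-en-1-one, diastereomer mixture | O=C1C=CC(CC1[Se]c5ccccc5)[C@H]2COc3cc(O[Si](C(C)C)(C(C)C)C(C)C)c(CC=C(C)C)cc3C24OCCO4 | intermediate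
15 | 6-(phenylseleninyl)-4-[(3S)-6-(3-methylbut-2-en-1-yl)-7-[(triisopropylsilyl)oxy]spiro[chromane-4,2'-[1,3]dioxolan]-3-yl]cyclohex-2-en-1-one, diastereomer mixture | O=C1C=CC(CC1[Se](=O)c5ccccc5)[C@H]2COc3cc(O[Si](C(C)C)(C(C)C)C(C)C)c(CC=C(C)C)cc3C24OCCO4 | intermediate
16 | 4-[(3S)-6-(3-methylbut-2-en-1-yl)-7-[(triisopropylsilyl)oxy]spiro[chromane-4,2'-[1,3]dioxolan]-3-yl]cyclohexa-2,5-dien-1-one | O=C1C=CC(C=C1)[C@H]2COc3cc(O[Si](C(C)C)(C(C)C)C(C)C)c(CC=C(C)C)cc3C24OCCO4 | intermediate
17 | 4-[(3S)-6-(3-methylbut-2-en-1-yl)-7-[(triisopropylsilyl)oxy]spiro[chromane-4,2'-[1,3]dioxolan]-3-yl]phenol | Oc1ccc(cc1)[C@H]2COc3cc(O[Si](C(C)C)(C(C)C)C(C)C)c(CC=C(C)C)cc3C24OCCO4 | intermediate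
18 | 2-methylbut-3-en-2-ol | CC(C)(O)C=C | starting material
19 | tert-butyl 2-methylbut-3-en-2-yl carbonate | CC(C)(C)OC(=O)OC(C)(C)C=C | intermediate
20 | (3S)-3-{4-[(2-methylbut-3-en-2-yl)oxy]phenyl}-6-(3-methylbut-2-en-1-yl)-7-[(triisopropylsilyl)oxy]spiro[chromane-4,2'-[1,3]dioxolane] | C=CC(C)(C)Oc1ccc(cc1)[C@H]2COc3cc(O[Si](C(C)C)(C(C)C)C(C)C)c(CC=C(C)C)cc3C24OCCO4 | intermediate
21 | 6-(3-methylbut-2-en-1-yl)-4-[(3S)-6-(3-methylbut-2-en-1-yl)-7-[(triisopropylsilyl)oxy]spiro[chromane-4,2'-[1,3]dioxolan]-3-yl]cyclohexa-2,4-dien-1-one | O=C1C=CC(=CC1CC=C(C)C)[C@H]2COc3cc(O[Si](C(C)C)(C(C)C)C(C)C)c(CC=C(C)C)cc3C24OCCO4 | intermediate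
22 | 2-(3-methylbut-2-en-1-yl)-4-[(3S)-6-(3-methylbut-2-en-1-yl)-7-[(triisopropylsilyl)oxy]spiro[chromane-4,2'-[1,3]dioxolan]-3-yl]phenol | CC(C)=CCc1cc(ccc1O)[C@H]2COc3cc(O[Si](C(C)C)(C(C)C)C(C)C)c(CC=C(C)C)cc3C24OCCO4 | intermediate
23 | (3S)-3-[4-hydroxy-3-(3-methylbut-2-en-1-yl)phenyl]-6-(3-methylbut-2-en-1-yl)spiro[chromane-4,2'-[1,3]dioxolan]-7-ol | CC(C)=CCc1cc(ccc1O)[C@H]2COc3cc(O)c(CC=C(C)C)cc3C24OCCO4 | intermediate
24 | (3S)-7-hydroxy-3-[4-hydroxy-3-(3-methylbut-2-en-1-yl)phenyl]-6-(3-methylbut-2-en-1-yl)chroman-4-one | CC(C)=CCc1cc(ccc1O)[C@H]2COc3cc(O)c(CC=C(C)C)cc3C2=O | target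

**Step count.** Total: 12 steps. Longest linear sequence: 11 steps (steps 1–8 and 10–12; step 9 is a one-step side branch).

**Steps most likely to fail**

1. Step 7 (key step). Enamine formation at the beta-branched aldehyde may be slow under catalytic conditions, so that methyl vinyl ketone oligomerises or adds twice, or the aldehyde self-condenses. Fallback, setting out from 9: condensation with pyrrolidine (K2CO3, toluene, 0 °C → rt) would give the preformed enamine (E)-1-{2-[(3S)-6-prenyl-7-(TIPS-oxy)spiro[chromane-4,2'-[1,3]dioxolan]-3-yl]ethenyl}pyrrolidine F1. As a stoichiometric, far stronger carbon nucleophile it should add to 10 in dioxane at room temperature. Hydrolysis with pH 5 acetate buffer at room temperature would release keto-aldehyde 11, which is isolated and closed in a separate operation (LiOH, i-PrOH, via 12) to rejoin the route at 13.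

2. Step 5. The donor-substituted aryl ketone may ketalise incompletely, and forcing the reaction risks epimerisation at C3 through an enol ether. Fallback, setting out from 7: thioketalisation with propane-1,3-dithiol and BF3·OEt2 (CH2Cl2, 0 °C), which is more favourable for deactivated aryl ketones, would give methyl 2-[(3S)-6-prenyl-7-(TIPS-oxy)spiro[chromane-4,2'-[1,3]dithian]-3-yl]acetate F2. Oxidative sulfur-to-oxygen exchange with PhI(OCOCF3)2 in ethylene glycol/MeCN over NaHCO3 at 0 °C would then deliver the dioxolane directly and return to the route at 8.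

3. Step 2. The allyl fragment may couple through its substituted terminus (giving the 1,1-dimethylallyl arene), or oxidative addition into the electron-rich, ortho-silyloxy bromide may be slow. Fallback, setting out from 2: Stille coupling with allyltributylstannane (Pd(PPh3)4, DMF, 95 °C), which has no regiochemical ambiguity, would give 2-hydroxy-5-(prop-2-en-1-yl)-4-(TIPS-oxy)benzaldehyde F3. Olefin cross-metathesis with excess 2-methylbut-2-ene (second-generation Grubbs catalyst, CH2Cl2, 40 °C) would then build the trisubstituted alkene and return to the route at 4.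

**Further compounds**
F1 | step 7 | (E)-1-{2-[(3S)-6-(3-methylbut-2-en-1-yl)-7-[(triisopropylsilyl)oxy]spiro[chromane-4,2'-[1,3]dioxolan]-3-yl]ethenyl}pyrrolidine | C1CCN(C1)/C=C/[C@H]2COc3cc(O[Si](C(C)C)(C(C)C)C(C)C)c(CC=C(C)C)cc3C24OCCO4
F2 | step 5 | methyl 2-[(3S)-6-(3-methylbut-2-en-1-yl)-7-[(triisopropylsilyl)oxy]spiro[chromane-4,2'-[1,3]dithian]-3-yl]acetate | COC(=O)C[C@H]1COc2cc(O[Si](C(C)C)(C(C)C)C(C)C)c(CC=C(C)C)cc2C13SCCCS3
F3 | step 2 | 2-hydroxy-5-(prop-2-en-1-yl)-4-[(triisopropylsilyl)oxy]benzaldehyde | O=Cc1cc(CC=C)c(O[Si](C(C)C)(C(C)C)C(C)C)cc1O
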